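Count half-lives of starting material, not hours. Midnight and summer look nearly the same, with equal charges and the same final temperature, but summer spends its first hour cold.

in all of them: starting material 0.056 M; coupling partner 0.112 M
- oak: free catalyst 0.28 mM; temperature 0 °C; run made earlier
- ash: free catalyst 0.42 mM; temperature 20 °C; run made earlier
- midnight: free catalyst 0.56 mM; temperature 35 °C; time 2.0 h
- noon: free catalyst 0.56 mM; temperature 5 °C; time 2.0 h
- summer: free catalyst 0.56 mM; at 5 °C until 1.0 h, from then on at 35 °C; time 2.0 h
- autumn: free catalyst 0.56 mM; temperature 20 °C; time 2.0 h

- oak (time / h: target / %, starting material / %): 1.00: 0, 99.2; 2.00: 0, 98.1; 2.50: 0.6, 97.8; 4.00: 0, 95.8; 6.00: 0.9, 93.9; 8.00: 0.8, 91.7; 15.0: 2.8, 86.0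
- ash (time / h: target / %, starting material / %): 0.667: 0.7, 96.0; 1.33: 1.6, 91.9; 2.00: 3.1, 89.1; 3.00: 5.0, 84.8; 4.00: 7.4, 81.1; 5.00: 9.3, 78.6

(standard deviation of a reading: 0.3 percentage points)

- reactions considered so far: free catalyst <-> dormant form; free catalyst + open intermediate <-> catalyst intermediate; coupling partner + catalyst intermediate -> free catalyst + target; starting material + free catalyst -> free catalyst + open intermediate; target + free catalyst <-> isomer of the product + free catalyst

- the flask that comes out highest in amount of target, in percent of the starting material charged, or "all alike" when all lie within 1.5 percentage points (midnight / noon / summer / autumn / all alike)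
- target at the end, in percent of the starting material charged, midnight
- target at the end, in percent of the starting material charged, noon
- target at the end, in percent of the starting material charged, summer
- target at the end, in percent of the starting material charged, autumn

1. The reckoning treats starting material as a pseudo-first-order decay, with a rate proportional to the catalyst charge. This is an assumption. The last reading of ash gives a half-life of 14.4 h, and the last reading of oak gives 68.9 h.

2. At equal catalyst, oak runs slower than ash by a factor of 3.19. The reckoning takes the logarithm of this factor as steady per degree.

3. At the charge of the four flasks, the half-life is 4.52 h at the temperature of midnight, 10.8 h at that of autumn and 25.8 h at that of noon.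

4. Midnight reaches 0.443 on the half-life count, which is the time at each temperature divided by the half-life there, summed.

5. The cold hour of summer counts 0.0388, while the first hour of midnight counts 0.221. So summer ends lower, at 0.260. Autumn counts 0.185 and noon 0.0776, so midnight has the highest count.

6. The count leaves 73.6% of the starting material in midnight and 83.5% in summer. At its last reading, ash shows target as 43.5% of the starting material lost. That share gives 11.5% target for midnight and 7.17% for summer.

7. The forecast, holding that “All rates scale with catalyst”, names midnight and gives 13% for midnight, 0.7% for noon, 6.8% for summer and 4.4% for autumn, which is higher than this reckoning for midnight and lower for summer.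

8. The flasks give 15.1% for midnight, 0.659% for noon, 8.69% for summer and 4.61% for autumn, so midnight is highest.

    free catalyst ⇌ dormant form (K = 0.330, k = 0.0170 /min, Ea = 105 kJ/mol, ΔH = −54.0 kJ/mol)
    free catalyst + open intermediate ⇌ catalyst intermediate (K = 180 /M, k = 120 /M/min, Ea = 61.0 kJ/mol, ΔH = 42.0 kJ/mol)
    coupling partner + catalyst intermediate → free catalyst + target (k = 16.0 /M/min, Ea = 43.0 kJ/mol)
    starting material + free catalyst → free catalyst + open intermediate (k = 7.10 /M/min, Ea = 48.0 kJ/mol)
    target + free catalyst ⇌ isomer of the product + free catalyst, rate k5*[free catalyst]*[target] forward; the back reaction follows from the equilibrium constant (K = 0.630, k = 49.0 /M/min, Ea = 37.0 kJ/mol, ΔH = 0 kJ/mol)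
    (constants at 35 °C)

Midnight holds 21.7% of its catalyst charge as dormant form, yet starting material stands at 72% of its charge against the counted 73.6%. Midnight is not at rest. At 20.0 h its count reaches 4.43, which leaves 4.64% of the starting material, and the flask shows 3.40%. Summer counts 4.24, which leaves 5.29%, and the flask shows 3.93%. The target gap of 6.4 percentage points closes: midnight rises from 15.1% to 59.1%, and summer reaches 58.8%.

Readings and results stem from a simulated flask on assumed constants; scatter was added.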